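## Plan

Labels and enabling feature: the tetralin is numbered C1–C8a and its benzo ring is ring C. Ring B is the aryl group on C1, ring A is the guaiacyl ring on carbinol C7'', and C8'' is the aryloxy methine. Carbon C4a lies ortho to C8a and para to the C7 oxygen. This is where O1 of a 6,7-dioxygenated coumarin is attached, and coumarin C4 maps onto the diarylmethine C1, so the lactone oxygen can become the leaving group on C4a.
Cuts, in retrosynthetic order: C7''–ring A; C3–CH3 (back to C3=CH2 and C3=O); C4–C4a; C3–C4 (methyl ketone from an amide); C2–CH3; C1–ring B; C8''–O(ring B).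
Forward order: the ring B boronic acid carrying the C7''–C9'' chain is added to the coumarin. The lactone is methylated and opened, its phenol is triflated and its carbonyl is turned into a methyl ketone. Palladium then closes the carbocycle, C3 receives its methyl group, and ring A is joined last.
Stereochemistry: C8'' comes from (S)-propane-1,2-diol with Mitsunobu inversion, and C1 from the Rh/(S)-SEGPHOS conjugate arylation. C2 comes from anti alkylation on the lactone, C3 from thermodynamically controlled hydrogen-atom-transfer hydrogenation, and C7'' from Felkin–Anh addition to the C8'' aldehyde.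

Key step: step 11

Assumption: for the parent coumarin and phenylboronic acid, (R)-SEGPHOS gives the (R)-4-arylchroman-2-one. The CIP ranking at C4 (C4a > aryl > C3) is the same here, so (S)-SEGPHOS is taken to give 4S.

Notation: ArB = 3-methoxy-4-{[(2R)-1-(triisopropylsilyloxy)propan-2-yl]oxy}phenyl. Target numbering is used in all Why lines.

## Route

Step 1
Reactants: 1 (S)-propane-1,2-diol
Product: 2 (2S)-1-(triisopropylsilyloxy)propan-2-ol
Conditions: TIPSCl (1.0 equiv), imidazole, CH2Cl2, 0 °C to rt
Reagents that add atoms: triisopropylsilyl chloride, CC(C)[Si](Cl)(C(C)C)C(C)C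
Why: Silyl ether formation; the bulky chlorosilane should react at the unhindered primary hydroxyl far faster than at the secondary one, and the stereocentre is not touched.

Step 2
Reactants: 2 (2S)-1-(triisopropylsilyloxy)propan-2-ol; 3 4-bromo-2-methoxyphenol
Product: 4 [(2R)-2-(4-bromo-2-methoxyphenoxy)propoxy]triisopropylsilane (ArB–Br)
Conditions: PPh3, DIAD, THF, 0 °C to rt
Reagents that add atoms: none
Why: Mitsunobu etherification; the phenoxide displaces the oxyphosphonium group of the secondary alcohol by SN2 with inversion, so the 2S carbinol becomes the 2R aryl ether that is C8'' of the target.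

Step 3
Reactants: 4 [(2R)-2-(4-bromo-2-methoxyphenoxy)propoxy]triisopropylsilane
Product: 7 {3-methoxy-4-[(2R)-1-(triisopropylsilyloxy)propan-2-yloxy]phenyl}boronic acid (ArB–B(OH)2), via aryllithium 5 (not isolated), via lithium aryltriisopropoxyborate 6 (not isolated)
Conditions: n-BuLi, THF, −78 °C; B(OiPr)3, −78 °C to rt; 1 M HCl, 0 °C
Reagents that add atoms: triisopropyl borate, CC(C)OB(OC(C)C)OC(C)C; water, O
Why: Bromine–lithium exchange, borate trapping and hydrolysis is the standard route to arylboronic acids, and the silyl and alkyl aryl ethers are inert to n-BuLi at −78 °C.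

Step 4
Reactants: 8 esculetin (6,7-dihydroxycoumarin)
Product: 9 isoscopoletin (6-hydroxy-7-methoxycoumarin)
Conditions: K2CO3 (1.0 equiv), MeI (1.0 equiv), DMF, 0 °C to rt
Reagents that add atoms: iodomethane, CI
Why: Williamson ether synthesis with limiting base; the 7-OH is the more acidic phenol because its anion is conjugated through C4a and the C3=C4 bond with the lactone carbonyl, so O7 should be alkylated preferentially.

Step 5
Reactants: 9 isoscopoletin
Product: 10 6-benzyloxy-7-methoxycoumarin
Conditions: BnBr, K2CO3, DMF, rt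
Reagents that add atoms: benzyl bromide, BrCc1ccccc1
Why: Williamson benzylation of the only remaining phenol masks the future C7 hydroxyl with a group that can be removed together with the ring A benzyl ether at the end.

Step 6
Reactants: 10 6-benzyloxy-7-methoxycoumarin; 7 ArB–B(OH)2
Product: 11 (4S)-4-ArB-6-benzyloxy-7-methoxychroman-2-one
Conditions: Rh(acac)(C2H4)2 (3 mol %), (S)-SEGPHOS (3.3 mol %), 7 (3 equiv), dioxane/H2O 10:1, 60 °C
Reagents that add atoms: none
Why: Hayashi–Miyaura asymmetric 1,4-addition to a coumarin; the aryl–rhodium species bearing (S)-SEGPHOS inserts the C3=C4 bond from one face of the flat lactone and hydrolysis of the rhodium enolate releases the 4S lactone, which fixes C1 of the target.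

Step 7
Reactants: 11 (4S)-4-ArB-6-benzyloxy-7-methoxychroman-2-one
Product: 13 (3R,4S)-4-ArB-6-benzyloxy-7-methoxy-3-methylchroman-2-one (3,4-trans), via lithium enolate 12 (not isolated)
Conditions: LiHMDS, THF, −78 °C; MeI, −78 to −40 °C
Reagents that add atoms: iodomethane, CI
Why: Lactone enolate alkylation; the pseudo-axial aryl group on the half-chair enolate shields one face, so MeI should enter anti to it and give the trans lactone, which fixes C2, while the low temperature prevents loss of phenoxide from the aryl ester enolate.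

Step 8
Reactants: 13 (3R,4S)-4-ArB-6-benzyloxy-7-methoxy-3-methylchroman-2-one
Product: 14 (2R,3S)-3-ArB-3-(5-benzyloxy-2-hydroxy-4-methoxyphenyl)-N-methoxy-N,2-dimethylpropanamide
Conditions: MeNH(OMe)·HCl, AlMe3, CH2Cl2, 0 °C to rt; cold 1 M HCl
Reagents that add atoms: N,O-dimethylhydroxylamine hydrochloride, CNOC.Cl
Why: Weinreb aminolysis of the reactive aryl ester with an aluminium amide is fast and non-basic, so C2 should not epimerise, and it liberates the phenol oxygen that marks C4a.

Step 9
Reactants: 14 (2R,3S)-3-ArB-3-(5-benzyloxy-2-hydroxy-4-methoxyphenyl)-N-methoxy-N,2-dimethylpropanamide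
Product: 15 (2R,3S)-3-ArB-3-[5-benzyloxy-4-methoxy-2-(trifluoromethylsulfonyloxy)phenyl]-N-methoxy-N,2-dimethylpropanamide
Conditions: PhNTf2, Et3N, CH2Cl2, 0 °C to rt
Reagents that add atoms: N-phenylbis(trifluoromethanesulfonimide), O=S(=O)(N(c1ccccc1)S(=O)(=O)C(F)(F)F)C(F)(F)F
Why: Phenol triflation with the mild triflimide reagent is selective for the phenoxide and, unlike triflic anhydride, does not activate the amide carbonyl.

Step 10
Reactants: 15 (2R,3S)-3-ArB-3-[5-benzyloxy-4-methoxy-2-(trifluoromethylsulfonyloxy)phenyl]-N-methoxy-N,2-dimethylpropanamide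
Product: 17 (3R,4S)-4-ArB-4-[5-benzyloxy-4-methoxy-2-(trifluoromethylsulfonyloxy)phenyl]-3-methylbutan-2-one, via magnesium hemiaminal alkoxide 16 (not isolated)
Conditions: MeMgBr, THF, −20 to 0 °C; cold 1 M HCl
Reagents that add atoms: methylmagnesium bromide, C[Mg]Br
Why: Weinreb ketone synthesis; the chelated tetrahedral adduct prevents a second addition, and aryl triflates tolerate MeMgBr at or below 0 °C when no transition metal is present.

Step 11
Reactants: 17 (3R,4S)-4-ArB-4-[5-benzyloxy-4-methoxy-2-(trifluoromethylsulfonyloxy)phenyl]-3-methylbutan-2-one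
Product: 18 (3R,4S)-4-ArB-6-benzyloxy-7-methoxy-3-methyl-3,4-dihydronaphthalen-2(1H)-one
Conditions: Pd(OAc)2 (10 mol %), XPhos (20 mol %), anhydrous K3PO4 (3 equiv), toluene (0.01 M), 90 °C, Ar
Reagents that add atoms: none
Why: Zerovalent palladium generated from Pd(OAc)2 and XPhos inserts into the C4a–OTf bond, phosphate removes a proton from the ketone methyl group, the carbon-bound enolate on divalent palladium completes a seven-membered palladacycle, and C–C reductive elimination forms C4–C4a. The closest known reaction type is the palladium-catalysed α-arylation of ketones in its intramolecular version with aryl halides or sulfonates. The one new ring closes in a formal 6-(enolexo) mode, with the enolate double bond lying outside the six-membered carbocycle. No stereocentre is created: C1 is not involved, and C2 should hold because the product enolises toward the much more acidic benzylic C4 and because the 1,2-trans isomer is in any case the more stable one. Site selectivity follows from ring size, since arylation at C2 would require a benzocyclobutene, and C- over O-arylation (the latter would give a 4H-chromene) relies on the preference of bulky biarylphosphine palladium enolates for C–C reductive elimination. The weak anhydrous base protects the triflate from S–O cleavage, and high dilution suppresses intermolecular arylation of the acidic tetralone.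

Step 12
Reactants: 18 (3R,4S)-4-ArB-6-benzyloxy-7-methoxy-3-methyl-3,4-dihydronaphthalen-2(1H)-one
Product: 19 (1S,2R)-1-ArB-7-benzyloxy-6-methoxy-2-methyl-3-methylidene-1,2,3,4-tetrahydronaphthalene
Conditions: Cp2TiMe2, toluene/THF, 70 °C, dark
Reagents that add atoms: dimethyltitanocene, C[Ti](C)(C1C=CC=C1)C1C=CC=C1
Why: Petasis methylenation; the thermally generated titanium methylidene is non-basic, so the easily enolised 2-tetralone undergoes cycloaddition and cycloreversion instead of the deprotonation a Wittig ylide would cause, and C2 keeps its configuration.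

Step 13
Reactants: 19 (1S,2R)-1-ArB-7-benzyloxy-6-methoxy-2-methyl-3-methylidene-1,2,3,4-tetrahydronaphthalene
Product: 20 (1S,2S,3R)-1-ArB-7-benzyloxy-6-methoxy-2,3-dimethyl-1,2,3,4-tetrahydronaphthalene
Conditions: Mn(dpm)3 (10 mol %), PhSiH3, TBHP, i-PrOH, rt
Reagents that add atoms: none
Why: Mukaiyama-type hydrogen-atom-transfer hydrogenation; the manganese hydride delivers H to the CH2 terminus and the tertiary C3 radical takes up the second H along the axial trajectory, which should give the equatorial C3 methyl trans to the C2 methyl while leaving the benzyl ether intact.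

Step 14
Reactants: 20 (1S,2S,3R)-1-ArB-7-benzyloxy-6-methoxy-2,3-dimethyl-1,2,3,4-tetrahydronaphthalene
Product: 21 (2R)-2-{4-[(1S,2S,3R)-7-benzyloxy-6-methoxy-2,3-dimethyl-1,2,3,4-tetrahydronaphthalen-1-yl]-2-methoxyphenoxy}propan-1-ol
Conditions: TBAF, THF, rt
Reagents that add atoms: none
Why: Fluoride-driven silyl ether cleavage frees the primary alcohol and affects no other group in the molecule.

Step 15
Reactants: 21 (2R)-2-{4-[(1S,2S,3R)-7-benzyloxy-6-methoxy-2,3-dimethyl-1,2,3,4-tetrahydronaphthalen-1-yl]-2-methoxyphenoxy}propan-1-ol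
Product: 22 (2R)-2-{4-[(1S,2S,3R)-7-benzyloxy-6-methoxy-2,3-dimethyl-1,2,3,4-tetrahydronaphthalen-1-yl]-2-methoxyphenoxy}propanal
Conditions: Dess–Martin periodinane, NaHCO3, CH2Cl2, 0 °C to rt; used at once
Reagents that add atoms: none
Why: Buffered Dess–Martin oxidation is fast and near neutral, stops at the aldehyde and should spare the configurationally labile α-aryloxy centre C8''.

Step 16
Reactants: 22 (2R)-2-{4-[(1S,2S,3R)-7-benzyloxy-6-methoxy-2,3-dimethyl-1,2,3,4-tetrahydronaphthalen-1-yl]-2-methoxyphenoxy}propanal; 23 1-benzyloxy-4-bromo-2-methoxybenzene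
Product: 25 (1S,2R)-1-(4-benzyloxy-3-methoxyphenyl)-2-{4-[(1S,2S,3R)-7-benzyloxy-6-methoxy-2,3-dimethyl-1,2,3,4-tetrahydronaphthalen-1-yl]-2-methoxyphenoxy}propan-1-ol (erythro), via aryllithium 24 (not isolated)
Conditions: 23, n-BuLi, THF, −78 °C; then 22, THF, −78 °C; H2O quench
Reagents that add atoms: none
Why: Aryllithium 1,2-addition under polar Felkin–Anh control; with weakly chelating lithium in THF the C8''–OAr bond stands perpendicular to the carbonyl and the nucleophile approaches anti to it past the hydrogen, which should give the anti (erythro) 7''S,8''R carbinol.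

Step 17
Reactants: 25 (1S,2R)-1-(4-benzyloxy-3-methoxyphenyl)-2-{4-[(1S,2S,3R)-7-benzyloxy-6-methoxy-2,3-dimethyl-1,2,3,4-tetrahydronaphthalen-1-yl]-2-methoxyphenoxy}propan-1-ol
Product: 26 (1S,2R)-1-(4-hydroxy-3-methoxyphenyl)-2-{4-[(1S,2S,3R)-7-hydroxy-6-methoxy-2,3-dimethyl-1,2,3,4-tetrahydronaphthalen-1-yl]-2-methoxyphenoxy}propan-1-ol (CID53359464)
Conditions: H2 (1 atm), 10% Pd/C, EtOAc/EtOH, rt, stopped after two equivalents of H2
Reagents that add atoms: none
Why: Catalytic hydrogenolysis cleaves both aryl benzyl ethers quickly under neutral conditions, whereas the secondary benzylic alcohol reacts much more slowly without acid and should survive.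

## Compound list

1 | (S)-propane-1,2-diol | C[C@H](O)CO | starting material
2 | (2S)-1-(triisopropylsilyloxy)propan-2-ol | C[C@H](O)CO[Si](C(C)C)(C(C)C)C(C)C | intermediate
3 | 4-bromo-2-methoxyphenol | COc1cc(Br)ccc1O | starting material
4 | [(2R)-2-(4-bromo-2-methoxyphenoxy)propoxy]triisopropylsilane | COc1cc(Br)ccc1O[C@H](C)CO[Si](C(C)C)(C(C)C)C(C)C | intermediate
5 | aryllithium ArB–Li | COc1cc([Li])ccc1O[C@H](C)CO[Si](C(C)C)(C(C)C)C(C)C | intermediate
6 | lithium ArB-triisopropoxyborate | [Li+].COc1cc([B-](OC(C)C)(OC(C)C)OC(C)C)ccc1O[C@H](C)CO[Si](C(C)C)(C(C)C)C(C)C | intermediate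
7 | {3-methoxy-4-[(2R)-1-(triisopropylsilyloxy)propan-2-yloxy]phenyl}boronic acid | COc1cc(B(O)O)ccc1O[C@H](C)CO[Si](C(C)C)(C(C)C)C(C)C | intermediate
8 | esculetin | O=c1ccc2cc(O)c(O)cc2o1 | starting material
9 | isoscopoletin (6-hydroxy-7-methoxycoumarin) | COc1cc2oc(=O)ccc2cc1O | intermediate
10 | 6-benzyloxy-7-methoxycoumarin | COc1cc2oc(=O)ccc2cc1OCc1ccccc1 | intermediate
11 | (4S)-4-ArB-6-benzyloxy-7-methoxychroman-2-one | O=C1C[C@@H](c2ccc(O[C@H](C)CO[Si](C(C)C)(C(C)C)C(C)C)c(OC)c2)c2cc(OCc3ccccc3)c(OC)cc2O1 | intermediate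
12 | lithium enolate of 11 | [Li+].[O-]C1=C[C@@H](c2ccc(O[C@H](C)CO[Si](C(C)C)(C(C)C)C(C)C)c(OC)c2)c2cc(OCc3ccccc3)c(OC)cc2O1 | intermediate
13 | (3R,4S)-4-ArB-6-benzyloxy-7-methoxy-3-methylchroman-2-one | O=C1[C@H](C)[C@@H](c2ccc(O[C@H](C)CO[Si](C(C)C)(C(C)C)C(C)C)c(OC)c2)c2cc(OCc3ccccc3)c(OC)cc2O1 | intermediate
14 | (2R,3S)-3-ArB-3-(5-benzyloxy-2-hydroxy-4-methoxyphenyl)-N-methoxy-N,2-dimethylpropanamide | CON(C)C(=O)[C@H](C)[C@@H](c1ccc(O[C@H](C)CO[Si](C(C)C)(C(C)C)C(C)C)c(OC)c1)c1cc(OCc2ccccc2)c(OC)cc1O | intermediate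
15 | aryl triflate of 14 | CON(C)C(=O)[C@H](C)[C@@H](c1ccc(O[C@H](C)CO[Si](C(C)C)(C(C)C)C(C)C)c(OC)c1)c1cc(OCc2ccccc2)c(OC)cc1OS(=O)(=O)C(F)(F)F | intermediate
16 | bromomagnesium hemiaminal alkoxide from 15 and MeMgBr | CON(C)C(C)(O[Mg]Br)[C@H](C)[C@@H](c1ccc(O[C@H](C)CO[Si](C(C)C)(C(C)C)C(C)C)c(OC)c1)c1cc(OCc2ccccc2)c(OC)cc1OS(=O)(=O)C(F)(F)F | intermediate
17 | (3R,4S)-4-ArB-4-[5-benzyloxy-4-methoxy-2-(trifluoromethylsulfonyloxy)phenyl]-3-methylbutan-2-one | CC(=O)[C@H](C)[C@@H](c1ccc(O[C@H](C)CO[Si](C(C)C)(C(C)C)C(C)C)c(OC)c1)c1cc(OCc2ccccc2)c(OC)cc1OS(=O)(=O)C(F)(F)F | intermediate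
18 | (3R,4S)-4-ArB-6-benzyloxy-7-methoxy-3-methyl-3,4-dihydronaphthalen-2(1H)-one | CC(C)[Si](C(C)C)(C(C)C)OC[C@@H](C)Oc1ccc(cc1OC)[C@H]1c2cc(OCc3ccccc3)c(OC)cc2CC(=O)[C@@H]1C | intermediate
19 | (1S,2R)-1-ArB-7-benzyloxy-6-methoxy-2-methyl-3-methylidene-1,2,3,4-tetrahydronaphthalene | CC(C)[Si](C(C)C)(C(C)C)OC[C@@H](C)Oc1ccc(cc1OC)[C@H]1c2cc(OCc3ccccc3)c(OC)cc2CC(=C)[C@@H]1C | intermediate
20 | (1S,2S,3R)-1-ArB-7-benzyloxy-6-methoxy-2,3-dimethyl-1,2,3,4-tetrahydronaphthalene | CC(C)[Si](C(C)C)(C(C)C)OC[C@@H](C)Oc1ccc(cc1OC)[C@H]1c2cc(OCc3ccccc3)c(OC)cc2C[C@@H](C)[C@@H]1C | intermediate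
21 | primary alcohol from 20 | OC[C@@H](C)Oc1ccc(cc1OC)[C@H]1c2cc(OCc3ccccc3)c(OC)cc2C[C@@H](C)[C@@H]1C | intermediate
22 | (2R)-α-aryloxy aldehyde from 21 | O=C[C@@H](C)Oc1ccc(cc1OC)[C@H]1c2cc(OCc3ccccc3)c(OC)cc2C[C@@H](C)[C@@H]1C | intermediate
23 | 1-benzyloxy-4-bromo-2-methoxybenzene | COc1cc(Br)ccc1OCc1ccccc1 | starting material
24 | 4-benzyloxy-3-methoxyphenyllithium | COc1cc([Li])ccc1OCc1ccccc1 | intermediate
25 | erythro (7''S,8''R) carbinol, bis(benzyl ether) | COc1cc([C@H](O)[C@@H](C)Oc2ccc([C@H]3c4cc(OCc5ccccc5)c(OC)cc4C[C@@H](C)[C@@H]3C)cc2OC)ccc1OCc1ccccc1 | intermediate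
26 | CID53359464 | COc1cc([C@H](O)[C@@H](C)Oc2ccc([C@H]3c4cc(O)c(OC)cc4C[C@@H](C)[C@@H]3C)cc2OC)ccc1O | target

## Step count and risks

Total step count: 17. Longest linear sequence: 15 steps (steps 1–3, then 6–17).

**Risk 1, step 11.** Oxidative addition into the electron-rich, ortho-hindered triflate may be slow. In that case base-mediated S–O cleavage of the triflate, O-arylation of the enolate or aldol self-condensation could compete with ring closure.

The fallback removes the external base and preforms the nucleophile.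
- It sets out from 17. Kinetic deprotonation at the methyl group (LiHMDS, TMSCl, THF, −78 °C) gives the terminal trimethylsilyl enol ether F1.
- F1 is treated with Pd(OAc)2, P(t-Bu)3 and Bu3SnF in toluene at 85 °C. Fluoride moves the enolate from silicon to tin, and the tin enolate transmetallates to the arylpalladium triflate.
- The same C4–C4a bond forms under essentially neutral conditions, and the route is rejoined at 18.

**Risk 2, step 6.** Insertion of the electron-rich 6,7-dialkoxycoumarin into the aryl–rhodium bond may be sluggish, so that protodeboronation of the boronic acid outruns conjugate addition.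

The fallback separates bond formation from stereocontrol.
- It sets out from 10 and 7. An oxidative Heck reaction (Pd(OAc)2, 1,10-phenanthroline, O2, DMF, 80 °C) gives the 4-arylcoumarin F2.
- Copper hydride asymmetric conjugate reduction follows (Cu(OAc)2, DTBM-SEGPHOS in the antipode that gives 4S, (EtO)2MeSiH, t-BuOH, toluene). It is expected to run on to the chroman-2-ol (lactol) F3.
- TEMPO/PhI(OAc)2 oxidation of the lactol returns the route to 11.

**Risk 3, step 16.** Facial selectivity may be poor if lithium chelation through the two guaiacyl oxygens of ring B competes with the Felkin–Anh pathway. Partial epimerisation of the aldehyde by the basic aryllithium is also possible.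

The fallback sets C7'' by hydride delivery instead of aryl delivery.
- It sets out from 22. The addition is run without regard to selectivity, and the crude mixture of 25 and the threo carbinol F4 is oxidised with Dess–Martin periodinane to the aryl ketone F5.
- Chelation-controlled reduction with Zn(BH4)2 in Et2O at −78 to 0 °C delivers hydride to the chelate from the side of the C8'' hydrogen. This should give the erythro alcohol, and the route is rejoined at 25.

## Further compounds

F1 | step 11 | trimethylsilyl enol ether of 17 (terminal, 2-silyloxybut-1-ene) | C=C(O[Si](C)(C)C)[C@H](C)[C@@H](c1ccc(O[C@H](C)CO[Si](C(C)C)(C(C)C)C(C)C)c(OC)c1)c1cc(OCc2ccccc2)c(OC)cc1OS(=O)(=O)C(F)(F)F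
F2 | step 6 | 4-ArB-6-benzyloxy-7-methoxycoumarin | O=c1cc(-c2ccc(O[C@H](C)CO[Si](C(C)C)(C(C)C)C(C)C)c(OC)c2)c2cc(OCc3ccccc3)c(OC)cc2o1
F3 | step 6 | (4S)-4-ArB-6-benzyloxy-7-methoxychroman-2-ol (anomeric mixture) | OC1C[C@@H](c2ccc(O[C@H](C)CO[Si](C(C)C)(C(C)C)C(C)C)c(OC)c2)c2cc(OCc3ccccc3)c(OC)cc2O1
F4 | step 16 | threo (7''R,8''R) epimer of 25 | COc1cc([C@@H](O)[C@@H](C)Oc2ccc([C@H]3c4cc(OCc5ccccc5)c(OC)cc4C[C@@H](C)[C@@H]3C)cc2OC)ccc1OCc1ccccc1
F5 | step 16 | (2R)-1-(4-benzyloxy-3-methoxyphenyl)-2-aryloxypropan-1-one from 25 and F4 | COc1cc(C(=O)[C@@H](C)Oc2ccc([C@H]3c4cc(OCc5ccccc5)c(OC)cc4C[C@@H](C)[C@@H]3C)cc2OC)ccc1OCc1ccccc1
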